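**Retrosynthetic overview**
1. 12 ⇐ 11: the C9–O bond is made last by allylic C–H hydroxylation (Se(IV) ene/[2,3]) of the Δ7 olefin; this is the key bond. The C6–O ester comes from acylation of diol 9.
2. 9 ⇐ 8: the cycloheptene is closed by ring-closing metathesis at C7=C8.
3. 8 ⇐ 6: the C4 carbinol comes from isopropyl addition to the cyclopentanone.
4. 6 ⇐ 1 + 2 + 3: one-flask enantioselective conjugate addition/anti-aldol sets C1, C5 and C6.
5. Ring order: cyclopentane (present in 1), then cycloheptene (RCM).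

Convention: daucane numbering is used for locants (C1 = methyl-bearing ring-fusion carbon, C4 = C(OH)iPr, C5 = ring-fusion CH, C6 = ester carbon, C7=C8 olefin with C8–Me, C9 = CHOH, C10 = CH2), β = face of the C1 methyl; catalogue chemicals are taken as commercially available.

**Step 1**
Reactants: 1 3-methylcyclopent-2-en-1-one; 2 4-bromo-2-methylbut-1-ene; 3 acrolein (prop-2-enal)
Product: 6 (2S,3S)-2-[(1S)-1-hydroxyprop-2-en-1-yl]-3-methyl-3-(3-methylbut-3-en-1-yl)cyclopentan-1-one, via Grignard reagent 4 (not isolated), via magnesium enolate 5 (not isolated)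
Conditions: 2, Mg, Et2O, rt; Cu(OTf)2 (3 mol %), chiral alkoxide-tethered imidazolinium (NHC) salt (4 mol %), Et2O, −30 °C, slow addition of 1; then 3, −78 °C; aq NH4Cl
Reagents that add atoms: none
Why: Proposed new method: a one-flask three-component union in which a chiral alkoxide-tethered NHC–Cu(I) catalyst (the alkoxide arm holds Mg, which binds the enone carbonyl, so the flat five-membered enone sits in a bimetallic pocket) transfers the primary alkyl group of 4 to one β-face of 1 through a Cu(III) intermediate and reductive elimination, setting the (S)-quaternary C1 (ligand enantiomer chosen accordingly) and releasing the regiodefined magnesium enolate 5 on the quaternary side, which adds 1,2 to acrolein through a closed Zimmerman–Traxler chair (E(O)-enolate gives the anti aldol, C6) on the face trans to the longer butenyl chain (C5); the closest known reaction type is Cu/NHC-catalysed asymmetric conjugate addition of Grignard reagents to β-methylcyclohexenones with electrophilic capture of the magnesium enolate, not yet shown as a single enantioselective operation on a β-methylcyclopentenone with a functionalised homoallyl Grignard and acrolein.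

**Step 2**
Reactants: 6; 7 isopropylmagnesium chloride
Product: 8 (1R,2S,3S)-2-[(1S)-1-hydroxyprop-2-en-1-yl]-3-methyl-3-(3-methylbut-3-en-1-yl)-1-(propan-2-yl)cyclopentan-1-ol
Conditions: 7 (3 equiv), LaCl3·2LiCl (1.1 equiv), THF, −20 → 0 °C; aq NH4Cl
Reagents that add atoms: none
Why: Lanthanum-promoted Grignard 1,2-addition, in which isopropyl approaches the ketone face trans to the adjacent C5 side chain (α-face) to give the 4β-OH/4α-iPr carbinol (C4 R), while the oxophilic, weakly basic La species suppresses enolisation, β-hydride reduction and retro-aldol.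

**Step 3**
Reactants: 8
Product: 9 (3R,3aS,4S,8aS)-6,8a-dimethyl-3-(propan-2-yl)-1,2,3,3a,4,7,8,8a-octahydroazulene-3,4-diol (4β,6α-dihydroxydauc-7-ene)
Conditions: Grubbs II (5 mol %), CH2Cl2 (5 mM), 40 °C
Reagents that add atoms: none
Why: Ring-closing olefin metathesis between the vinyl carbinol and the 1,1-disubstituted olefin forms the trisubstituted C7=C8 bond and the trans-fused cycloheptene; no stereocentre is touched, the trans fusion being fixed at C1/C5 in step 1.

**Step 4**
Reactants: 9; 10 4-methoxybenzoyl chloride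
Product: 11 (3R,3aS,4S,8aS)-3-hydroxy-6,8a-dimethyl-3-(propan-2-yl)-1,2,3,3a,4,7,8,8a-octahydroazulen-4-yl 4-methoxybenzoate
Conditions: 10 (1.5 equiv), Et3N, DMAP (0.2 equiv), CH2Cl2, 0 °C → rt
Reagents that add atoms: none
Why: DMAP-catalysed acylation (Einhorn/Steglich type) is selective for the secondary allylic C6–OH over the hindered tertiary C4–OH and proceeds with retention at C6.

**Step 5**
Reactants: 11
Product: 12 (3R,3aS,4S,7R,8aR)-3,7-dihydroxy-6,8a-dimethyl-3-(propan-2-yl)-1,2,3,3a,4,7,8,8a-octahydroazulen-4-yl 4-methoxybenzoate (target; 4β,9β-dihydroxy-6α-(4-methoxybenzoyloxy)dauc-7-ene)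
Conditions: SeO2 (30 mol %), t-BuOOH (3 equiv, in decane), CH2Cl2, rt
Reagents that add atoms: tert-butyl hydroperoxide, CC(C)(C)OO (oxygen relayed through the SeO2 catalyst)
Why: Riley-type SeO2/t-BuOOH allylic hydroxylation, in which ene attack of Se(IV) on C7 removes the pseudoaxial H9β (the ring allylic C–H aligned with the π-bond in the trans-fused chair; C6–H is deactivated by the ester) and the suprafacial [2,3]-sigmatropic shift returns the olefin to C7=C8 and delivers oxygen to the same β-face of C9, giving the axial 9β-alcohol cis to the angular methyl (C9 R), a prediction by analogy with axial allylic hydroxylation of rigid cycloalkenes.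

**Compound list**
1 | 3-methylcyclopent-2-en-1-one | CC1=CC(=O)CC1 | starting material
2 | 4-bromo-2-methylbut-1-ene | CC(=C)CCBr | starting material
3 | acrolein (prop-2-enal) | C=CC=O | starting material
4 | (3-methylbut-3-en-1-yl)magnesium bromide | CC(=C)CC[Mg]Br | intermediate
5 | bromomagnesium (3S)-3-methyl-3-(3-methylbut-3-en-1-yl)cyclopent-1-en-1-olate | Br[Mg]OC1=C[C@@](C)(CCC(C)=C)CC1 | intermediate
6 | (2S,3S)-2-[(1S)-1-hydroxyprop-2-en-1-yl]-3-methyl-3-(3-methylbut-3-en-1-yl)cyclopentan-1-one | O[C@@H](C=C)[C@H]1C(=O)CC[C@]1(C)CCC(C)=C | intermediate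
7 | isopropylmagnesium chloride | CC(C)[Mg]Cl | starting material
8 | (1R,2S,3S)-2-[(1S)-1-hydroxyprop-2-en-1-yl]-3-methyl-3-(3-methylbut-3-en-1-yl)-1-(propan-2-yl)cyclopentan-1-ol | O[C@@H](C=C)[C@H]1[C@](O)(C(C)C)CC[C@]1(C)CCC(C)=C | intermediate
9 | (3R,3aS,4S,8aS)-6,8a-dimethyl-3-(propan-2-yl)-1,2,3,3a,4,7,8,8a-octahydroazulene-3,4-diol | O[C@H]1C=C(C)CC[C@@]2(C)CC[C@@](O)(C(C)C)[C@H]12 | intermediate
10 | 4-methoxybenzoyl chloride | COc1ccc(cc1)C(Cl)=O | starting material
11 | (3R,3aS,4S,8aS)-3-hydroxy-6,8a-dimethyl-3-(propan-2-yl)-1,2,3,3a,4,7,8,8a-octahydroazulen-4-yl 4-methoxybenzoate | COc1ccc(cc1)C(=O)O[C@H]1C=C(C)CC[C@@]2(C)CC[C@@](O)(C(C)C)[C@H]12 | intermediate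
12 | (3R,3aS,4S,7R,8aR)-3,7-dihydroxy-6,8a-dimethyl-3-(propan-2-yl)-1,2,3,3a,4,7,8,8a-octahydroazulen-4-yl 4-methoxybenzoate | COc1ccc(cc1)C(=O)O[C@H]1C=C(C)[C@H](O)C[C@@]2(C)CC[C@@](O)(C(C)C)[C@H]12 | target

**Totals**
Total steps: 5. Longest linear sequence: 5 (1 → 6 → 8 → 9 → 11 → 12).

**Three steps most likely to fail**

Step 1 (the proposed new step). The risks are insufficient ee on the five-membered enone and modest face or anti/syn control in the aldol. The fallback uses known chemistry and sets out from 2 (as its Grignard reagent 4) and commercial 3-ethoxycyclopent-2-en-1-one (CCOC1=CC(=O)CC1). 1,2-Addition gives the bromomagnesium 3-ethoxy-1-(3-methylbut-3-en-1-yl)cyclopent-2-en-1-olate F1, which on acidic hydrolysis (Stork–Danheiser transposition) gives 3-(3-methylbut-3-en-1-yl)cyclopent-2-en-1-one F2. Cu/chiral-NHC-catalysed conjugate addition of Me3Al then sets the quaternary centre and gives dimethylaluminium (3S)-3-methyl-3-(3-methylbut-3-en-1-yl)cyclopent-1-en-1-olate F3, captured with Et3SiOTf as triethyl{[(3S)-3-methyl-3-(3-methylbut-3-en-1-yl)cyclopent-1-en-1-yl]oxy}silane F4. MeLi cleaves the silyl ether to lithium (3S)-3-methyl-3-(3-methylbut-3-en-1-yl)cyclopent-1-en-1-olate F5, and MgBr2·OEt2 converts this into the magnesium enolate, so the sequence comes back to the route at 5, which is carried on with 3 to 6 as in step 1. If the ee is still short, it is raised by recrystallising 9 or 11.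

Step 5. The risks are competing oxidation of the C8 methyl, attack from the α-face giving the 9α-epimer, and over-oxidation. The fallback sets out from 11: chromium(VI) allylic oxidation (CrO3·3,5-dimethylpyrazole, CH2Cl2, −20 °C) at the only allylic CH2 gives (3R,3aS,4S,8aR)-3-hydroxy-6,8a-dimethyl-7-oxo-3-(propan-2-yl)-1,2,3,3a,4,7,8,8a-octahydroazulen-4-yl 4-methoxybenzoate F8. Luche reduction (NaBH4, CeCl3·7H2O, MeOH, −78 °C), with hydride arriving from the α-face opposite the angular methyl, comes back to the route at 12.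

Step 2. The risks are retro-aldol of the β-alkoxy ketone, enolisation and reduction by the Grignard reagent. The fallback sets out from 6: silylation (Et3SiCl, imidazole, DMF) gives (2S,3S)-3-methyl-3-(3-methylbut-3-en-1-yl)-2-[(1S)-1-(triethylsilyloxy)prop-2-en-1-yl]cyclopentan-1-one F6, which cannot fragment. Addition of 7 (LaCl3·2LiCl, or i-PrLi/CeCl3) gives (1R,2S,3S)-3-methyl-3-(3-methylbut-3-en-1-yl)-1-(propan-2-yl)-2-[(1S)-1-(triethylsilyloxy)prop-2-en-1-yl]cyclopentan-1-ol F7, and Bu4NF (THF) comes back to the route at 8.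

**Further compounds**
F1 | step 1 | bromomagnesium 3-ethoxy-1-(3-methylbut-3-en-1-yl)cyclopent-2-en-1-olate (racemic) | CCOC1=CC(O[Mg]Br)(CCC(C)=C)CC1
F2 | step 1 | 3-(3-methylbut-3-en-1-yl)cyclopent-2-en-1-one | O=C1C=C(CCC(C)=C)CC1
F3 | step 1 | dimethylaluminium (3S)-3-methyl-3-(3-methylbut-3-en-1-yl)cyclopent-1-en-1-olate | C[Al](C)OC1=C[C@@](C)(CCC(C)=C)CC1
F4 | step 1 | triethyl{[(3S)-3-methyl-3-(3-methylbut-3-en-1-yl)cyclopent-1-en-1-yl]oxy}silane | CC[Si](CC)(CC)OC1=C[C@@](C)(CCC(C)=C)CC1
F5 | step 1 | lithium (3S)-3-methyl-3-(3-methylbut-3-en-1-yl)cyclopent-1-en-1-olate | [Li]OC1=C[C@@](C)(CCC(C)=C)CC1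
F6 | step 2 | (2S,3S)-3-methyl-3-(3-methylbut-3-en-1-yl)-2-[(1S)-1-(triethylsilyloxy)prop-2-en-1-yl]cyclopentan-1-one | CC[Si](CC)(CC)O[C@@H](C=C)[C@H]1C(=O)CC[C@]1(C)CCC(C)=C
F7 | step 2 | (1R,2S,3S)-3-methyl-3-(3-methylbut-3-en-1-yl)-1-(propan-2-yl)-2-[(1S)-1-(triethylsilyloxy)prop-2-en-1-yl]cyclopentan-1-ol | CC[Si](CC)(CC)O[C@@H](C=C)[C@H]1[C@](O)(C(C)C)CC[C@]1(C)CCC(C)=C
F8 | step 5 | (3R,3aS,4S,8aR)-3-hydroxy-6,8a-dimethyl-7-oxo-3-(propan-2-yl)-1,2,3,3a,4,7,8,8a-octahydroazulen-4-yl 4-methoxybenzoate | COc1ccc(cc1)C(=O)O[C@H]1C=C(C)C(=O)C[C@@]2(C)CC[C@@](O)(C(C)C)[C@H]12
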